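Ring A of the isoflavone is disconnected at C4a–C5 and C8–C8a. The C4a=C8a enone double bond of ring C then comes from a monocyclic 4-pyranone, and the 1,3-related oxygens on C5 and C7 come from a 1,1,3-trioxygenated butadiene. One operation, a Diels–Alder addition followed by loss of p-toluenesulfenic acid and methanol, should build aromatic ring A with both oxygens in place. The dienophile is a 4-pyranone that already carries the complete 4-methoxy-3-prenylphenyl ring B on C3 and a p-tolylsulfinyl group on C5, which acts as activator, regiochemical director and leaving group.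

Key step: step 7

Assumption: sulfoxide 6 is used as the racemate; sulfur is the only stereogenic element before step 7 and is expelled there, so the sulfinyl compounds are racemic and the achiral target is unaffected. "Prenyl" means 3-methylbut-2-en-1-yl. Compounds 1, 4, 6, 8, 11 and 12 are taken to be catalogue materials.

Step 1
Reactants: 1 3-bromo-4-methoxyphenylacetic acid
Product: 3 2-(3-bromo-4-methoxyphenyl)-N-methoxy-N-methylacetamide, via acyl imidazolide 2 (not isolated)
Conditions: CDI (1.1 equiv), CH2Cl2, 25 °C; then MeNH(OMe)·HCl (1.2 equiv), 25 °C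
Reagents that add atoms: N,O-dimethylhydroxylamine hydrochloride, Cl.CNOC
Why: CDI turns the acid into its acyl imidazolide, which the hydroxylamine aminolyses (standard CDI amide coupling to a Weinreb amide); the amide is preferred to an ester because its adduct in step 3 stops cleanly at the ketone.

Step 2
Reactants: 3 2-(3-bromo-4-methoxyphenyl)-N-methoxy-N-methylacetamide; 4 tributyl(3-methylbut-2-en-1-yl)stannane
Product: 5 N-methoxy-2-(4-methoxy-3-prenylphenyl)-N-methylacetamide
Conditions: Pd(PPh3)4 (5 mol %), DMF, 100 °C
Reagents that add atoms: none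
Why: Stille coupling, in which zerovalent palladium inserts into the aryl C–Br bond, prenyl is transferred from tin and reductive elimination at the unsubstituted allyl terminus should give the linear 3-prenyl arene under neutral conditions that leave the amide alone.

Step 3
Reactants: 5 N-methoxy-2-(4-methoxy-3-prenylphenyl)-N-methylacetamide; 6 rac-methyl p-tolyl sulfoxide
Product: 7 rac-1-(4-methoxy-3-prenylphenyl)-3-(p-tolylsulfinyl)propan-2-one
Conditions: 6 (1.5 equiv), LiN(iPr)2 (1.5 equiv), THF, −78 °C; then 5, −78 → −40 °C; aq NH4Cl
Reagents that add atoms: none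
Why: Acylation of the α-sulfinyl carbanion by the N-methoxy-N-methyl amide (Weinreb ketone synthesis) gives a chelated lithium adduct that collapses to the β-keto sulfoxide only on quench, so neither over-addition nor deprotonation of the acidic product consumes the carbanion.

Step 4
Reactants: 7 rac-1-(4-methoxy-3-prenylphenyl)-3-(p-tolylsulfinyl)propan-2-one; 8 N,N-dimethylformamide dimethyl acetal
Product: 10 rac-3-(4-methoxy-3-prenylphenyl)-5-(p-tolylsulfinyl)-4H-pyran-4-one, via bis-enaminone 9 (not isolated)
Conditions: 8 (6 equiv), PhMe, 100 °C; evaporate; then 1 M aq HCl, THF, 0 → 25 °C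
Reagents that add atoms: water, O
Why: Both methylene groups flanking the ketone (one sulfinyl-activated, one benzylic) condense with the amide acetal (double aminomethylenation, known for 1,3-disubstituted acetones), and aqueous acid then hydrolyses one enamine to an enol whose oxygen adds to the other enaminone carbon with loss of dimethylamine (cyclocondensation to a 3,5-disubstituted 4-pyranone); the sulfoxide has no β-hydrogen on an sp3 carbon and should survive the heating.

Step 5
Reactants: 11 1,1-dimethoxyethene; 12 acetyl chloride
Product: 13 4,4-dimethoxybut-3-en-2-one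
Conditions: Et3N (1.1 equiv), Et2O, 0 → 25 °C
Reagents that add atoms: none
Why: C-Acylation of the nucleophilic CH2 of the ketene acetal by the acid chloride, with amine-assisted loss of HCl, should give the push–pull β,β-dimethoxy enone (known acylation of ketene acetals).

Step 6
Reactants: 13 4,4-dimethoxybut-3-en-2-one
Product: 14 1,1-dimethoxy-3-(trimethylsilyloxy)buta-1,3-diene
Conditions: TMSCl (1.3 equiv), Et3N (1.5 equiv), ZnCl2 (cat.), PhMe, 40 °C; filter, distil
Reagents that add atoms: chlorotrimethylsilane, C[Si](C)(C)Cl
Why: Enol silylation of the only enolisable position, the acetyl CH3, under the amine/ZnCl2 conditions used for Danishefsky-type dienes gives the 2-silyloxy diene, which is isolated without aqueous contact.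

Step 7
Reactants: 10 rac-3-(4-methoxy-3-prenylphenyl)-5-(p-tolylsulfinyl)-4H-pyran-4-one; 14 1,1-dimethoxy-3-(trimethylsilyloxy)buta-1,3-diene
Product: 17 7-hydroxy-5-methoxy-3-(4-methoxy-3-prenylphenyl)-4H-chromen-4-one, via cis-fused cycloadduct 15 (not isolated), via 5,8-dihydrochromenone ketal 16 (not isolated)
Conditions: 14 (3 equiv), PhMe, 25 → 80 °C, N2; then 1 M aq HCl, THF, 25 °C
Reagents that add atoms: none
Why: Proposed new method: the CH2 terminus of diene 14, on which both donor groups concentrate the HOMO, attacks C6 of pyranone 10 (future C8a, β to the ketone and to the sulfinyl group) while the ketene acetal carbon bonds to the sulfinyl-bearing C5 (future C4a) in a concerted but asynchronous normal-demand Diels–Alder (4+2) cycloaddition. Ring A, a six-membered carbocycle, is closed intermolecularly by this cycloaddition, which forms C4a–C5 and C8–C8a at once; the closest known reaction type is the cycloaddition–elimination–aromatisation of sulfinyl- or halo-activated quinones and chromones with 1,1-dialkoxy-3-silyloxybutadienes, and the untested element is a monocyclic 4-pyranone as dienophile. Suprafacial addition gives cis-fused 15 with the angular sulfinyl group and H-8a syn, so warming should bring about the sulfoxide syn elimination of p-toluenesulfenic acid and regenerate C4a=C8a in 16; this is completed before acid is added so that no C7 ketone can open ring C by β-elimination of the ring oxygen. Acid then expels methanol across C5 and C8 and cleaves the silyl ether, which aromatises ring A with OMe on C5 and OH on C7. The stereocentres created at C4a and C8a, and the sulfur centre, are all destroyed, so no stereocontrol is required. The step needs site selectivity for C5=C6 of the pyranone over the aryl-bearing C2=C3 bond and the orientation that places the ketal carbon on C4a; both are secured by the sulfinyl group, which activates only the double bond it sits on and makes its β-carbon the most electrophilic site.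

Step 8
Reactants: 17 7-hydroxy-5-methoxy-3-(4-methoxy-3-prenylphenyl)-4H-chromen-4-one
Product: 18 5,7-dihydroxy-3-(4-methoxy-3-prenylphenyl)-4H-chromen-4-one
Conditions: MgI2·OEt2 (3 equiv), THF, 60 °C; then H2O
Reagents that add atoms: none
Why: Magnesium chelates the C4 carbonyl and the peri C5 methoxy oxygen, so iodide should cleave only that methyl ether by SN2 attack at methyl (chelation-directed Lewis-acid ether cleavage), while the unchelated 4'-methoxy group, the free 7-hydroxyl and the prenyl alkene are untouched under aprotic conditions.

Compound list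
1 | 3-bromo-4-methoxyphenylacetic acid | COc1ccc(CC(=O)O)cc1Br | starting material
2 | 2-(3-bromo-4-methoxyphenyl)-1-(imidazol-1-yl)ethan-1-one (acyl imidazolide, not isolated) | COc1ccc(CC(=O)n2ccnc2)cc1Br | intermediate
3 | 2-(3-bromo-4-methoxyphenyl)-N-methoxy-N-methylacetamide | COc1ccc(CC(=O)N(C)OC)cc1Br | intermediate
4 | tributyl(3-methylbut-2-en-1-yl)stannane | CCCC[Sn](CCCC)(CCCC)CC=C(C)C | starting material
5 | N-methoxy-2-[4-methoxy-3-(3-methylbut-2-en-1-yl)phenyl]-N-methylacetamide | COc1ccc(CC(=O)N(C)OC)cc1CC=C(C)C | intermediate
6 | rac-methyl p-tolyl sulfoxide | Cc1ccc(S(C)=O)cc1 | starting material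
7 | rac-1-[4-methoxy-3-(3-methylbut-2-en-1-yl)phenyl]-3-(p-tolylsulfinyl)propan-2-one | COc1ccc(CC(=O)CS(=O)c2ccc(C)cc2)cc1CC=C(C)C | intermediate
8 | N,N-dimethylformamide dimethyl acetal | COC(OC)N(C)C | starting material
9 | rac-1,5-bis(dimethylamino)-2-(4-methoxy-3-prenylphenyl)-4-(p-tolylsulfinyl)penta-1,4-dien-3-one (enamine geometry not controlled, not isolated) | CN(C)C=C(C(=O)C(=CN(C)C)S(=O)c1ccc(C)cc1)c1ccc(OC)c(CC=C(C)C)c1 | intermediate
10 | rac-3-(4-methoxy-3-prenylphenyl)-5-(p-tolylsulfinyl)-4H-pyran-4-one | Cc1ccc(S(=O)c2cocc(-c3ccc(OC)c(CC=C(C)C)c3)c2=O)cc1 | intermediate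
11 | 1,1-dimethoxyethene | C=C(OC)OC | starting material
12 | acetyl chloride | CC(=O)Cl | starting material
13 | 4,4-dimethoxybut-3-en-2-one | COC(OC)=CC(C)=O | intermediate
14 | 1,1-dimethoxy-3-(trimethylsilyloxy)buta-1,3-diene | COC(OC)=CC(=C)O[Si](C)(C)C | intermediate
15 | rac-cis-5,5-dimethoxy-3-(4-methoxy-3-prenylphenyl)-4a-(p-tolylsulfinyl)-7-(trimethylsilyloxy)-4a,5,8,8a-tetrahydro-4H-chromen-4-one (sulfinyl on C4a and H on C8a syn; relative configuration shown, both sulfur epimers; not isolated) | COC1(OC)C=C(O[Si](C)(C)C)C[C@@H]2OC=C(c3ccc(OC)c(CC=C(C)C)c3)C(=O)[C@]12S(=O)c4ccc(C)cc4 | intermediate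
16 | 5,5-dimethoxy-3-(4-methoxy-3-prenylphenyl)-7-(trimethylsilyloxy)-5,8-dihydro-4H-chromen-4-one (not isolated) | COC1(OC)C=C(O[Si](C)(C)C)Cc2occ(-c3ccc(OC)c(CC=C(C)C)c3)c(=O)c21 | intermediate
17 | 7-hydroxy-5-methoxy-3-(4-methoxy-3-prenylphenyl)-4H-chromen-4-one | COc1ccc(-c2coc3cc(O)cc(OC)c3c2=O)cc1CC=C(C)C | intermediate
18 | 5,7-dihydroxy-3-[4-methoxy-3-(3-methylbut-2-en-1-yl)phenyl]-4H-chromen-4-one (EANPDB:LEGU_00239) | COc1ccc(-c2coc3cc(O)cc(O)c3c2=O)cc1CC=C(C)C | target

Total step count: 8. Longest linear sequence: 6 steps (1, 2, 3, 4, 7, 8); steps 5 and 6 make the diene in a two-step side branch.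

Steps most likely to fail

Step 7. The diene may add stepwise as a carbon nucleophile at C6 of the pyranone and the adduct may then open ring C instead of closing ring A. Alternatively the pyranone may be too weak a dienophile, so that the diene is hydrolysed or oligomerised first. The fallback uses only known chemistry, sets out from acid 1 and returns at target 18, taking ring A from phloroglucinol. Friedel–Crafts acylation of phloroglucinol with 1 (BF3·OEt2, 80 °C) should give 2-(3-bromo-4-methoxyphenyl)-1-(2,4,6-trihydroxyphenyl)ethan-1-one F1. One-carbon ring closure with DMF, MsCl and BF3·OEt2 should give 3-(3-bromo-4-methoxyphenyl)-5,7-dihydroxy-4H-chromen-4-one F2. Stille coupling of F2 with stannane 4 (Pd(PPh3)4, DMF, 100 °C) then installs the prenyl group last, after all BF3 chemistry, and gives 18.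

Step 4. The second condensation at the benzylic methylene may stall once the sulfinyl-activated methylene has become a deactivating vinylogous amide, or the sulfoxide may degrade during acid closure. The fallback sets out from ketone 7 and returns at pyranone 10, formylating the benzylic carbon through its enolate. One equivalent of 8 at 25 °C in CH2Cl2 should react only at the sulfinyl-activated methylene to give 4-(dimethylamino)-1-(4-methoxy-3-prenylphenyl)-3-(p-tolylsulfinyl)but-3-en-2-one F3. Claisen formylation of the benzylic position (NaH, HCO2Et, THF, 0 → 25 °C) should give 5-(dimethylamino)-1-hydroxy-2-(4-methoxy-3-prenylphenyl)-4-(p-tolylsulfinyl)penta-1,4-dien-3-one F4. Buffered acetic acid then closes the ring by addition of the enol oxygen to the enaminone carbon with loss of dimethylamine, giving 10.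

Step 3. Proton transfer from the benzylic methylene of amide 5 to the sulfinyl carbanion may outrun addition to the carbonyl, returning starting material on quench. The fallback sets out from amide 5 and returns at ketone 7, using a more electrophilic carbonyl and restoring the oxidation level afterwards. Reduction of 5 with iBu2AlH (THF, −78 °C) should give 2-(4-methoxy-3-prenylphenyl)acetaldehyde F5, used crude. Addition of lithiated 6 at −78 °C should give 1-(4-methoxy-3-prenylphenyl)-3-(p-tolylsulfinyl)propan-2-ol F6 as a diastereomer mixture. Dess–Martin periodinane (NaHCO3, CH2Cl2) oxidises the carbinol to 7 without touching the sulfoxide or the alkene.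

Further compounds
F1 | step 7 | 2-(3-bromo-4-methoxyphenyl)-1-(2,4,6-trihydroxyphenyl)ethan-1-one | COc1ccc(CC(=O)c2c(O)cc(O)cc2O)cc1Br
F2 | step 7 | 3-(3-bromo-4-methoxyphenyl)-5,7-dihydroxy-4H-chromen-4-one | COc1ccc(-c2coc3cc(O)cc(O)c3c2=O)cc1Br
F3 | step 4 | rac-4-(dimethylamino)-1-(4-methoxy-3-prenylphenyl)-3-(p-tolylsulfinyl)but-3-en-2-one (enamine geometry not controlled) | COc1ccc(CC(=O)C(=CN(C)C)S(=O)c2ccc(C)cc2)cc1CC=C(C)C
F4 | step 4 | rac-5-(dimethylamino)-1-hydroxy-2-(4-methoxy-3-prenylphenyl)-4-(p-tolylsulfinyl)penta-1,4-dien-3-one (double-bond geometry not controlled) | COc1ccc(C(=CO)C(=O)C(=CN(C)C)S(=O)c2ccc(C)cc2)cc1CC=C(C)C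
F5 | step 3 | 2-(4-methoxy-3-prenylphenyl)acetaldehyde | COc1ccc(CC=O)cc1CC=C(C)C
F6 | step 3 | 1-(4-methoxy-3-prenylphenyl)-3-(p-tolylsulfinyl)propan-2-ol (mixture of diastereomers, racemic) | COc1ccc(CC(O)CS(=O)c2ccc(C)cc2)cc1CC=C(C)C
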